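**Assumptions:** Lignan numbering is used (ring O–C7(Ar)–C8(C9H2OH)–C8′(C7′H(OH)Ar)–C9′H2); the target is (7S,8R,7′S,8′S). The hand of the Ir ligand in step 5 is chosen (and checked by Mosher analysis of 7) to give the (1S,2R) diol; I have not assigned which SEGPHOS enantiomer does this.

## Retrosynthetic overview
1. Target 14 ⇐ tris-TIPS ether 13 (global desilylation).
2. 13 ⇐ acid 11 by forming C8′–C9′: decarboxylative alkoxymethyl-radical 5-exo cyclization onto the styrene, then oxidation of the benzylic radical and capture by water. This closes the only ring (the THF) and sets C8′ and C7′.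
3. 11 ⇐ alcohol 9 + bromoacetic acid (supplies C9′); 9 ⇐ vinyl alcohol 8 + aryl bromide 4 (Heck).
4. 8 ⇐ diol 7 ⇐ aldehyde 5 + vinyl ethylene carbonate (Ir-catalysed anti-(hydroxymethyl)allylation; sets C7 and C8).
5. 4 and 5 ⇐ catechol (methylation, para-bromination, silylation, formylation).

## Route

**Step 1**
Reactants: 1, catechol
Product: 2, 2-methoxyphenol (guaiacol)
Conditions: MeI (0.5 equiv relative to catechol), K2CO3, acetone, reflux; base extraction/distillation
Reagents that add atoms: iodomethane, CI
Why: Williamson mono-O-methylation, with excess catechol suppressing veratrole; no stereocentre.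

**Step 2**
Reactants: 2, guaiacol
Product: 3, 4-bromo-2-methoxyphenol
Conditions: NBS (1.0 equiv), MeCN, 0 °C → rt
Reagents that add atoms: N-bromosuccinimide, O=C1CCC(=O)N1Br
Why: Electrophilic aromatic bromination; the free OH is the stronger director, so Br enters para to OH.

**Step 3**
Reactants: 3, 4-bromo-2-methoxyphenol
Product: 4, (4-bromo-2-methoxyphenoxy)triisopropylsilane
Conditions: TIPSCl, imidazole, DMF, rt
Reagents that add atoms: chlorotriisopropylsilane, CC(C)[Si](Cl)(C(C)C)C(C)C
Why: Phenol silylation; the aryl TIPS ether tolerates n-BuLi, the Ir and Pd steps, NaH and photoredox, and is removed by fluoride at the end.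

**Step 4**
Reactants: 4, aryl bromide
Product: 5, 3-methoxy-4-(triisopropylsilyloxy)benzaldehyde
Conditions: n-BuLi, THF, −78 °C; then DMF, −78 → 0 °C; aq NH4Cl
Reagents that add atoms: N,N-dimethylformamide, CN(C)C=O
Why: Br–Li exchange then Bouveault formylation; the lithium is para to the silyloxy group, so no silyl migration pathway exists.

**Step 5**
Reactants: 5, aldehyde; 6, 4-vinyl-1,3-dioxolan-2-one (vinyl ethylene carbonate, racemic)
Product: 7, (1S,2R)-2-ethenyl-1-[3-methoxy-4-(triisopropylsilyloxy)phenyl]propane-1,3-diol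
Conditions: [Ir(cod)Cl]2 (2.5 mol %), SEGPHOS (5 mol %, hand per assumption), 4-Cl-3-NO2-C6H3CO2H (10 mol %), K3PO4 (cat.), i-PrOH (2 equiv), THF, 90 °C
Reagents that add atoms: none (i-PrOH supplies H only; CO2 is lost from 6)
Why: Krische transfer-hydrogenative carbonyl (hydroxymethyl)allylation: 6 ionises with loss of CO2 to an (E)-σ-allyl-iridium that adds through a closed chair transition state, giving the anti diol (C7/C8 as in the target), with the ligand setting absolute configuration.

**Step 6**
Reactants: 7, diol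
Product: 8, (1S,2R)-1-[3-methoxy-4-(triisopropylsilyloxy)phenyl]-2-[(triisopropylsilyloxy)methyl]but-3-en-1-ol
Conditions: TIPSCl (1.1 equiv), imidazole, CH2Cl2, 0 °C
Reagents that add atoms: chlorotriisopropylsilane, CC(C)[Si](Cl)(C(C)C)C(C)C
Why: Selective silylation of the primary OH over the hindered secondary benzylic OH; TIPS is chosen over TBS because it resists 1,3-O→O migration in step 8.

**Step 7**
Reactants: 8, vinyl alcohol; 4, aryl bromide
Product: 9, (1S,2R,3E)-1,4-bis[3-methoxy-4-(triisopropylsilyloxy)phenyl]-2-[(triisopropylsilyloxy)methyl]but-3-en-1-ol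
Conditions: Pd2(dba)3 (2 mol %), [HP(t-Bu)3]BF4 (8 mol %), Cy2NMe, dioxane, 80 °C
Reagents that add atoms: none
Why: Mizoroki–Heck arylation at the terminal alkene carbon; β-hydride elimination toward the new benzylic carbon gives the conjugated (E)-styrene and leaves C7 and C8 untouched.

**Step 8**
Reactants: 9, alcohol; 10, bromoacetic acid
Product: 11, 2-{[(1S,2R,3E)-1,4-bis[3-methoxy-4-(triisopropylsilyloxy)phenyl]-2-[(triisopropylsilyloxy)methyl]but-3-en-1-yl]oxy}acetic acid
Conditions: NaH (3.5 equiv), BrCH2CO2H (1.5 equiv), THF, cat. Bu4NI, 0 → 45 °C; pH 4 work-up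
Reagents that add atoms: none
Why: Williamson etherification of the only free hydroxyl (O7) with sodium bromoacetate; this installs C9′ as an α-alkoxy acid, a radical precursor.

**Step 9**
Reactants: 11, acid
Product: 13, (S)-[3-methoxy-4-(triisopropylsilyloxy)phenyl]{(3S,4R,5S)-5-[3-methoxy-4-(triisopropylsilyloxy)phenyl]-4-[(triisopropylsilyloxy)methyl]oxolan-3-yl}methanol (via N-acyloxyphthalimide 12, not isolated)
Conditions: NHPI, DIC, DMAP (cat.), CH2Cl2, rt; filter, evaporate; then fac-Ir(ppy)3 (1 mol %), degassed MeCN/H2O 4:1, blue LEDs, rt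
Reagents that add atoms: water, O (the C7′ hydroxyl); N-hydroxyphthalimide, O=C1c2ccccc2C(=O)N1O, is present only in transient 12
Why: Proposed new method: excited Ir(III) reduces ester 12, which loses CO2 and phthalimide to give the O7–CH2• radical; this cyclizes 5-exo onto C8′ through a Beckwith–Houk chair with the C7 aryl and C8 CH2OTIPS groups pseudo-equatorial, placing the new C8′ substituent cis to the aryl and trans to CH2OTIPS (8′S). Ir(IV) then oxidizes the electron-rich benzylic radical to the cation, and water adds to the A(1,3)-minimized conformer anti to the bulkier C8 branch (predicted 7′S, substrate-controlled). Closest known reactions are the intermolecular photoredox oxyalkylation of styrenes with N-acyloxyphthalimides and water, and 5-exo cyclizations of alkoxymethyl radicals.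

**Step 10**
Reactants: 13, tris-TIPS ether
Product: 14, target, 4-[(S)-hydroxy{(3S,4R,5S)-5-(4-hydroxy-3-methoxyphenyl)-4-(hydroxymethyl)oxolan-3-yl}methyl]-2-methoxyphenol
Conditions: TBAF (4 equiv), AcOH (4 equiv), THF, 0 °C → rt
Reagents that add atoms: none
Why: Fluoride desilylation of two aryl and one primary alkyl TIPS ether; AcOH buffering avoids base-induced quinone-methide formation, so C7 and C7′ are not scrambled.

## Compound list
1 | catechol | Oc1ccccc1O | starting material
2 | 2-methoxyphenol | COc1ccccc1O | intermediate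
3 | 4-bromo-2-methoxyphenol | COc1cc(Br)ccc1O | intermediate
4 | (4-bromo-2-methoxyphenoxy)triisopropylsilane | COc1cc(Br)ccc1O[Si](C(C)C)(C(C)C)C(C)C | intermediate
5 | 3-methoxy-4-(triisopropylsilyloxy)benzaldehyde | COc1cc(C=O)ccc1O[Si](C(C)C)(C(C)C)C(C)C | intermediate
6 | 4-vinyl-1,3-dioxolan-2-one (racemic) | C=CC1COC(=O)O1 | starting material
7 | (1S,2R)-2-ethenyl-1-aryl-propane-1,3-diol | O[C@H](c1ccc(O[Si](C(C)C)(C(C)C)C(C)C)c(OC)c1)[C@@H](CO)C=C | intermediate
8 | (1S,2R) primary TIPS ether of 7 | O[C@H](c1ccc(O[Si](C(C)C)(C(C)C)C(C)C)c(OC)c1)[C@@H](CO[Si](C(C)C)(C(C)C)C(C)C)C=C | intermediate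
9 | (1S,2R,3E)-1,4-diaryl homoallylic alcohol | O[C@H](c1ccc(O[Si](C(C)C)(C(C)C)C(C)C)c(OC)c1)[C@@H](CO[Si](C(C)C)(C(C)C)C(C)C)/C=C/c1ccc(O[Si](C(C)C)(C(C)C)C(C)C)c(OC)c1 | intermediate
10 | bromoacetic acid | OC(=O)CBr | starting material
11 | O7-carboxymethyl ether of 9 | OC(=O)CO[C@H](c1ccc(O[Si](C(C)C)(C(C)C)C(C)C)c(OC)c1)[C@@H](CO[Si](C(C)C)(C(C)C)C(C)C)/C=C/c1ccc(O[Si](C(C)C)(C(C)C)C(C)C)c(OC)c1 | intermediate
12 | N-acyloxyphthalimide of 11 (not isolated) | O=C(CO[C@H](c1ccc(O[Si](C(C)C)(C(C)C)C(C)C)c(OC)c1)[C@@H](CO[Si](C(C)C)(C(C)C)C(C)C)/C=C/c1ccc(O[Si](C(C)C)(C(C)C)C(C)C)c(OC)c1)ON1C(=O)c2ccccc2C1=O | intermediate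
13 | tris-TIPS ether of the target | COc1cc([C@@H](O)[C@@H]2CO[C@H](c3ccc(O[Si](C(C)C)(C(C)C)C(C)C)c(OC)c3)[C@H]2CO[Si](C(C)C)(C(C)C)C(C)C)ccc1O[Si](C(C)C)(C(C)C)C(C)C | intermediate
14 | target (7S,8R,7′S,8′S) | COc1cc([C@@H](O)[C@@H]2CO[C@H](c3ccc(O)c(OC)c3)[C@H]2CO)ccc1O | target

## Summary
Total steps: 10 (step 9 is a one-pot activation/cyclization). Longest linear sequence: 10 (catechol → 14; bromide 4 is used in steps 4 and 7).

Steps most likely to fail:
1. **Step 9 (radical cyclization/hydroxylation).** Risks are modest selectivity at C7′, E1 loss from the benzylic cation, and β-scission of the alkoxymethyl radical. Fallback: run the cascade in DMSO so the benzylic cation is trapped Kornblum-style as the C7′ ketone (C8′ then sits trans by equilibration), and set 7′S by reagent-controlled CBS reduction.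
2. **Step 8 (O-alkylation of the hindered benzylic alkoxide).** Risks are low conversion and silyl migration. Fallback: avoid the alkoxide by Rh2(OAc)4-catalysed O–H insertion of a diazoacetate into alcohol 8 before the Heck step, then mild ester cleavage (Me3SnOH).
3. **Step 5 (Ir-catalysed (hydroxymethyl)allylation).** Risks are dr/ee with the electron-rich aldehyde and the unverified ligand hand. Fallback: chiral-phosphoric-acid-catalysed allylboration of 5 with an (E)-γ-(silyloxymethyl)allyl pinacolboronate, which gives the same anti adduct with O9 already silylated and removes step 6.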